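**Plan**

- Retrosynthetic cuts: (i) the bond from the exocyclic CH2 to the enolic ring CH of the triketone (reductive Knoevenagel; the CH2 is taken back to an aldehyde); (ii) the cyclopentane bond between the C(OH)(CH3) carbon and the ring CH that carries that CH2 (aldol); (iii) the prenyl–C(quaternary) bond and the ring–acyl bond of the six-membered ring.
- Enabling feature: in the cyclopentane, the tertiary carbinol carbon, the adjacent ring CH and its exocyclic carbon form a β-hydroxy aldehyde once that carbon is at the aldehyde level. Opening this ring bond leaves a 1,6-keto aldehyde whose ten carbons are those of (R)-limonene with its ring C=C cut, the isopropenyl-bearing centre already in place.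
- Forward, terpene half: periodic acid cuts the C1–C2 bond of (4R)-limonene 1,2-oxide; an L-proline aldol addition then re-closes the ring one carbon smaller, leaving the old C2 outside the ring as the aldehyde. This cyclopentane is the only ring closed in the route; the six-membered ring is bought as methylphloroglucinol.
- Forward, triketone half and union: Friedel–Crafts acylation of 2-methylphloroglucinol, enantioselective dearomative prenylation at the methylated carbon, then proline/Hantzsch ester reductive alkylation with the aldehyde.
- Stereochemistry: the isopropenyl carbon comes from limonene; the ring CH and the carbinol carbon come from the aldol (resident centre and L-proline acting in the same sense); the quaternary carbon comes from the chiral palladium catalyst.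

Key step: step 2

Remark: the six-membered triketone ring is drawn throughout in the enol tautomer of the target SMILES; its tautomers interconvert freely and the CIP labels refer to the tautomer drawn.

**Step 1**
Reactants: 1 (4R)-limonene 1,2-oxide (commercial cis/trans mixture)
Product: 3 (3R)-6-oxo-3-(prop-1-en-2-yl)heptanal, via limonene-1,2-diol 2 (not isolated)
Conditions: H5IO6 (1.2 equiv), THF/H2O, 0 °C to rt
Reagents that add atoms: water, O
Why: Acid-catalysed hydrolysis of either epoxide diastereomer gives diol 2, which undergoes periodate glycol cleavage between the former ring carbons C1 and C2 to the methyl ketone and the aldehyde; the isopropenyl-bearing centre is remote and the 1,1-disubstituted alkene should be inert to cold aqueous periodic acid.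

**Step 2**
Reactants: 3 (3R)-6-oxo-3-(prop-1-en-2-yl)heptanal
Product: 5 (1S,2R,5R)-2-hydroxy-2-methyl-5-(prop-1-en-2-yl)cyclopentane-1-carbaldehyde, via proline enamine 4 (not isolated)
Conditions: L-proline (20 mol %), CH2Cl2 (0.05 M), rt
Reagents that add atoms: none
Why: L-Proline condenses with the aldehyde of 3 (faster than with the methyl ketone) to give the (E)-enamine 4, whose α-carbon adds to the ketone carbonyl held by a hydrogen bond to the carboxylic acid, and hydrolysis then returns the catalyst; the closest known reaction type is the proline-catalysed intramolecular aldol addition (enolexo aldolisation) of dicarbonyl compounds. The cyclopentane closes 5-exo-trig in the enolexo sense, with both the enamine C=C and the ketone C=O outside the new ring. The carbaldehyde-bearing carbon (1S) is set trans to the isopropenyl group by the resident (5R) centre from limonene, which sits pseudo-equatorial in the envelope transition state; this is also the enamine face to which L-proline directs an electrophile, so catalyst and substrate act in the same sense, and the centre stays epimerisable through the enamine towards the more stable trans arrangement. The carbinol carbon (2R) follows from the hydrogen-bonded transition state, in which the ketone oxygen must lie next to the exocyclic enamine CH–N to reach the acid; in a forming five-membered ring this places OH cis to CHO and methyl trans, as in known 5-enolexo aldolisations of keto aldehydes. The step needs donor selectivity (aldehyde enamine, not ketone enolate, which would give an acetylcyclopentanol) and must stop before loss of water. Amine instead of hydroxide catalysis should secure the first, and room temperature without added acid the second.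

**Step 3**
Reactants: 6 2-methylbenzene-1,3,5-triol (2-methylphloroglucinol)
Product: 7 2-methyl-1-(2,4,6-trihydroxy-3-methylphenyl)propan-1-one
Conditions: isobutyryl chloride (1.1 equiv), AlCl3 (4 equiv), PhNO2, 65 °C; then ice/aq. HCl
Reagents that add atoms: isobutyryl chloride, CC(C)C(Cl)=O
Why: Friedel–Crafts C-acylation of the symmetrical, strongly activated triol should occur once at one of its two equivalent free ring positions, because the first acyl group deactivates the ring against a second acylation.

**Step 4**
Reactants: 7 2-methyl-1-(2,4,6-trihydroxy-3-methylphenyl)propan-1-one
Product: 8 (6R)-3,5-dihydroxy-6-methyl-6-(3-methylbut-2-en-1-yl)-2-(2-methylpropanoyl)cyclohexa-2,4-dien-1-one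
Conditions: prenyl methyl carbonate (1.0 equiv), Pd2(dba)3·CHCl3 (2.5 mol %), N,N'-(trans-cyclohexane-1,2-diyl)bis[2-(diphenylphosphanyl)benzamide] (6 mol %, enantiomer chosen for the configuration of 8), THF, 0 °C to rt
Reagents that add atoms: prenyl methyl carbonate (methyl 3-methylbut-2-en-1-yl carbonate), COC(=O)OCC=C(C)C
Why: Proposed new method: zerovalent palladium ionises the carbonate to a π-prenyl palladium cation and, after loss of CO2, methoxide, which deprotonates 7; the phenoxide then attacks the unsubstituted allyl terminus from outside the metal through its most electron-rich carbon, the methylated one, so that the ring is dearomatised and the quaternary centre forms inside the chiral pocket of the bis(phosphine) ligand, which must tell the two faces of the flat nucleophile apart by the acyl group on one flank (any O-prenyl ether should re-ionise under palladium and funnel to the C-product); the closest known reaction types are the palladium-catalysed asymmetric allylic dearomatisation of substituted naphthols and the racemic dearomative allylation of acylphloroglucinols; the ligand enantiomer that leads to the (R) centre would be assigned by a test reaction.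

**Step 5**
Reactants: 5 (1S,2R,5R)-2-hydroxy-2-methyl-5-(prop-1-en-2-yl)cyclopentane-1-carbaldehyde; 8 (6R)-3,5-dihydroxy-6-methyl-6-(3-methylbut-2-en-1-yl)-2-(2-methylpropanoyl)cyclohexa-2,4-dien-1-one
Product: 10 (6R)-3,5-dihydroxy-4-{[(1S,2R,5R)-2-hydroxy-2-methyl-5-(prop-1-en-2-yl)cyclopentyl]methyl}-6-methyl-6-(3-methylbut-2-en-1-yl)-2-(2-methylpropanoyl)cyclohexa-2,4-dien-1-one (target), via alkylidene triketone 9 (not isolated)
Conditions: Hantzsch ester (diethyl 2,6-dimethyl-1,4-dihydropyridine-3,5-dicarboxylate, 1.2 equiv), L-proline (20 mol %), CH2Cl2, rt
Reagents that add atoms: none
Why: Proline-catalysed Knoevenagel condensation of aldehyde 5 with the acidic ring CH of 8 gives the electron-poor alkylidene 9, which should be reduced at once by conjugate hydride transfer from the dihydropyridine (three-component reductive alkylation of cyclic 1,3-diones); no stereocentre is formed or touched, the aldehyde α-centre is already in its more stable trans arrangement, and the isopropenyl and prenyl alkenes are not hydride acceptors.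

**Compound list**

1 | (4R)-limonene 1,2-oxide, i.e. (4R)-1-methyl-4-(prop-1-en-2-yl)-7-oxabicyclo[4.1.0]heptane, cis/trans mixture at the epoxide | C=C(C)[C@@H]1CCC2(C)OC2C1 | starting material
2 | (4R)-1-methyl-4-(prop-1-en-2-yl)cyclohexane-1,2-diol (trans-diol; C1/C2 configuration is lost in the cleavage) | C=C(C)[C@@H]1CCC(C)(O)C(O)C1 | intermediate
3 | (3R)-6-oxo-3-(prop-1-en-2-yl)heptanal | C=C(C)[C@H](CCC(C)=O)CC=O | intermediate
4 | (2S)-1-[(1E,3R)-6-oxo-3-(prop-1-en-2-yl)hept-1-en-1-yl]pyrrolidine-2-carboxylic acid (proline enamine of 3) | C=C(C)[C@H](CCC(C)=O)/C=C/N1CCC[C@H]1C(O)=O | intermediate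
5 | (1S,2R,5R)-2-hydroxy-2-methyl-5-(prop-1-en-2-yl)cyclopentane-1-carbaldehyde (CHO cis to OH, trans to isopropenyl) | C=C(C)[C@@H]1CC[C@@](C)(O)[C@H]1C=O | intermediate
6 | 2-methylbenzene-1,3,5-triol (2-methylphloroglucinol) | Cc1c(O)cc(O)cc1O | starting material
7 | 2-methyl-1-(2,4,6-trihydroxy-3-methylphenyl)propan-1-one | CC(C)C(=O)c1c(O)cc(O)c(C)c1O | intermediate
8 | (6R)-3,5-dihydroxy-6-methyl-6-(3-methylbut-2-en-1-yl)-2-(2-methylpropanoyl)cyclohexa-2,4-dien-1-one | C1=C(O)[C@@](C)(CC=C(C)C)C(=O)C(C(=O)C(C)C)=C1O | intermediate
9 | Knoevenagel adduct of 5 and 8: the former ring CH of 8 carries an exocyclic C=CH–cyclopentyl double bond (E/Z not defined), all four stereocentres as in 10 | C=C(C)[C@@H]1CC[C@@](C)(O)[C@H]1C=C1C(=O)[C@@](C)(CC=C(C)C)C(=O)C(C(=O)C(C)C)=C1O | intermediate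
10 | (6R)-3,5-dihydroxy-4-{[(1S,2R,5R)-2-hydroxy-2-methyl-5-(prop-1-en-2-yl)cyclopentyl]methyl}-6-methyl-6-(3-methylbut-2-en-1-yl)-2-(2-methylpropanoyl)cyclohexa-2,4-dien-1-one | C=C(C)[C@@H]1CC[C@@](C)(O)[C@H]1CC1=C(O)[C@@](C)(CC=C(C)C)C(=O)C(C(=O)C(C)C)=C1O | target

**Step count**

Total steps: 5. Longest linear sequence: 3 steps (1 → 3 → 5 → 10, or 6 → 7 → 8 → 10).

**Steps most likely to fail**

1. Step 4 (proposed new method). The risk is weak discrimination between the two faces of the flat phloroglucinolate by the chiral catalyst, together with competing allylation at the unsubstituted ring carbon or through the branched allyl terminus. The fallback sets out from 7 and uses the known base-mediated dearomative prenylation of methylated acylphloroglucinols (prenyl bromide, NaOMe, MeOH, 0 °C), which should give the racemic dienone F1. Its enantiomers are separated by preparative chromatography on a chiral stationary phase, and the (R)-enantiomer re-enters the route as 8.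

2. Step 2. The risk is ring closure through the other ketone orientation, which would put the hydroxyl trans to the aldehyde, or loss of water from the aldol product. The fallback sets out from 3 and accepts the dehydration: aldol condensation with piperidinium acetate should give the cyclopentene carbaldehyde F2. Nucleophilic epoxidation (H2O2, NaOH, MeOH, 0 °C) on the face away from the isopropenyl group should then give the epoxy aldehyde F3. Reductive cleavage of its Cα–O bond with SmI2 (THF/MeOH, −78 °C), followed by equilibration of the aldehyde α-centre to the trans arrangement, comes back to the route at 5. The hydroxyl configuration is then fixed by the epoxide face and no longer by the aldol transition state.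

3. Step 5. The risk is slow condensation at the hindered, α-branched aldehyde, which leaves time for retro-aldol cleavage or dehydration of the β-hydroxy aldehyde and for a second conjugate addition of the triketone to the alkylidene. The fallback sets out from 5 and 8 and separates condensation from reduction: Knoevenagel condensation in the presence of thiophenol (piperidine cat., EtOH, rt) should intercept the alkylidene as the isolable sulfide F4 (mixture at the new CH–S carbon). Radical desulfurisation (Bu3SnH, AIBN, toluene, 80 °C), the C–S bond being activated by the adjacent enol π-system, comes back to the route at 10.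

**Further compounds**

F1 | step 4 | racemic 3,5-dihydroxy-6-methyl-6-(3-methylbut-2-en-1-yl)-2-(2-methylpropanoyl)cyclohexa-2,4-dien-1-one | C1=C(O)C(C)(CC=C(C)C)C(=O)C(C(=O)C(C)C)=C1O
F2 | step 2 | (5S)-2-methyl-5-(prop-1-en-2-yl)cyclopent-1-ene-1-carbaldehyde | C=C(C)[C@@H]1CCC(C)=C1C=O
F3 | step 2 | 5-methyl-2-(prop-1-en-2-yl)-6-oxabicyclo[3.1.0]hexane-1-carbaldehyde, epoxide oxygen trans to the isopropenyl group | C=C(C)[C@@H]1CC[C@@]2(C)O[C@@]12C=O
F4 | step 5 | phenyl sulfide adduct of 9: the exocyclic carbon between the cyclopentane and the triketone ring carries SPh (configuration at that carbon not defined) | C=C(C)[C@@H]1CC[C@@](C)(O)[C@H]1C(Sc1ccccc1)C1=C(O)[C@@](C)(CC=C(C)C)C(=O)C(C(=O)C(C)C)=C1O
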